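We charge equal amounts of the two reactants, c(electrophile) = 0.050 M and c(nucleophile) = 0.0500 M, add c(scavenger) = 0.0600 M, vary c(free base) between flasks, and keep the mass balance of the electrophile.

| flask | electrophile | nucleophile | free base | scavenger | remark | time |
|---|---|---|---|---|---|---|
| violet | 0.050 M | 0.050 M | 0.018 M | 0.060 M | run made earlier |  |
| grey | 0.050 M | 0.050 M | 0.034 M | 0.060 M | run made earlier |  |
| south-east | 0.050 M | 0.0500 M | 0.0250 M | 0.0600 M |  | 4.0 h |
| south-west | 0.050 M | 0.0500 M | 0.0330 M | 0.0600 M |  | 4.0 h |
| east | 0.050 M | 0.0500 M | 0.0420 M | 0.0600 M |  | 4.0 h |

- violet (time / h: electrophile / %, target / %): 0.333: 76.8, 14.2; 0.667: 61.6, 17.0; 1.50: 40.3, 16.2; 4.00: 17.0, 11.3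
- grey (time / h: electrophile / %, target / %): 0.500: 68.8, 17.4; 1.33: 42.6, 17.1; 2.50: 26.8, 13.7; 4.00: 17.1, 10.4

(each reading ± 0.5 percentage points)

- part of the electrophile that has reacted at the end, south-east
- part of the electrophile that has reacted at the end, south-west
- part of the electrophile that has reacted at the end, east
- what raising the concentration of free base from its lowest to its highest value here does to the part of the electrophile that has reacted (changes below 5 percentage points count as none) (it rises / it falls / no change)

At 4.00 h the violet run enters 17.0% of the electrophile as still there and 11.3% as target, which leaves 71.7% in forms we do not read. Target falls from 17.0% at 0.667 h while electrophile goes on falling, so we assume, as our own reckoning, that target is used up by a further electrophile and that half of the unread entry was once target. Adding that half to the target entry gives the throughput, the concentration of electrophile that has passed through target: 0.0236 M in violet. The grey run, with about twice the free base, gives 0.0233 M, and the electrophile left differs by less than the scatter of 0.5 percentage points. In violet the throughput also exceeds the free base charged, so on our assumption it is not held to that charge. We therefore read the electrophile loss as zero order in free base over these runs and enter the violet books for all three new flasks, 83.0% reacted.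

The forecast gives 83%, 83% and 83%, with the trend no change, on its own ground: “Free base seems to affect only the target slightly, through its later loss, not the conversion.”

South-east, south-west and east give 83.0%, 83.0% and 83.0%, and the trend is no change, a change of 0.028 points from lowest to highest free base, with 99.7% of the free base still free at the end of south-east.

    nucleophile + acid set free ⇌ idle adduct, settled at all times (K = 28.0 L mol⁻¹)
    acid set free + free base ⇌ salt of the base, settled at all times (K = 200 L mol⁻¹)
    electrophile + target → side product (k = 0.530 L mol⁻¹ min⁻¹)
    electrophile + nucleophile → acid set free + target (k = 0.260 L mol⁻¹ min⁻¹)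
    nucleophile + acid set free ⇌ protonated nucleophile, settled at all times (K = 2.00 × 10⁵ L mol⁻¹)
    acid set free + scavenger → scavenged by-product (k = 24.0 L mol⁻¹ min⁻¹)

In south-east the throughput is 0.0235 M, which with 13% of the nucleophile free, 0.0202 M of protonated nucleophile and 2.83 × 10⁻⁶ M of idle adduct makes up the nucleophile charge. For east, with the other amounts and the time held, the part of the electrophile reacted has moved by 5 points at 0.0447 M or 0.0566 M of nucleophile. The neighbour of south-east with 0.013 M of nucleophile reacts 30.3% and holds 1.42% of target, so its throughput is 0.00793 M, or 61.0% of its nucleophile charge, with 9.5% still free.

(The readings stem from a simulated flask for substances that don't exist.)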